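**Retrosynthetic overview**
1. The target is the C4 ester of cryptomeridiol (eudesmane-4α,11-diol) with acetylisocupressic acid. The C4–O ester bond and the C2–C3 bond of eudesmane ring A (C1–C2–C3–C4–C5–C10) are cut in one move, giving acetylisocupressic acid and the 2,3-seco-eudesmane elemol (as its C11 silyl ether).
2. Enabling feature: the ester oxygen sits on C4, a tertiary ring-A carbon that carries a methyl group and lies 1,4 to C1. Opened at C2–C3, ring A is a 1,5-diene (vinyl C1=C2 on quaternary C10, isopropenyl C3=C4 on C5, both equatorial and trans on ring B). Joining its two terminal CH2 groups puts a cation exactly on C4, the eudesmyl cation of the biosynthesis.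
3. Platinum takes the part the proton plays at C1 in nature, and the diterpene acid ends the cyclization at C4. Ring closure, the C4 stereocentre and the hindered tertiary ester are therefore made together.
4. Ring order: the labdane decalin and eudesmane ring B come in with the chiral-pool terpenes (+)-isocupressic acid and (−)-elemol. Eudesmane ring A is the only ring closed, and it is closed last.
5. Flanking steps: acetylation of C15–OH of the acid, silylation and final desilylation of C11–OH.

Key step: step 3

Assumption: (+)-isocupressic acid and (−)-elemol are taken as purchasable natural products; natural (−)-elemol is the (1R,3S,4S) isomer, whose three stereocentres become C7, C5 and C10 of the eudesmane half unchanged.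

Step 1
Reactants: 1 (+)-isocupressic acid [15-hydroxylabda-8(17),13E-dien-19-oic acid]
Product: 3 acetylisocupressic acid [15-acetoxylabda-8(17),13E-dien-19-oic acid], via mixed acetic anhydride 2 (not isolated)
Conditions: Ac2O (3 equiv), DMAP (cat.), pyridine, 0 °C to rt; then H2O, rt
Reagents that add atoms: acetic anhydride, CC(=O)OC(C)=O
Why: DMAP-catalysed acylation (nucleophilic acyl substitution) acetylates the primary allylic C15–OH and also the carboxyl group, and water then cleaves the mixed anhydride 2 at its unhindered acetyl carbonyl, so the neopentyl C19 carboxyl group returns free; no stereocentre is touched.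

Step 2
Reactants: 4 (−)-elemol [2-[(1R,3S,4S)-4-ethenyl-4-methyl-3-(prop-1-en-2-yl)cyclohexyl]propan-2-ol]
Product: 5 elemol triethylsilyl ether
Conditions: TESOTf, 2,6-lutidine, CH2Cl2, −78 to 0 °C
Reagents that add atoms: triethylsilyl trifluoromethanesulfonate, CC[Si](CC)(CC)OS(=O)(=O)C(F)(F)F
Why: Silylation of the hindered tertiary C11–OH with a silyl triflate (2,6-lutidine buffers the triflic acid, so the 1,5-diene is left alone) removes the only other O–H nucleophile from the key step; no stereocentre is touched.

Step 3
Reactants: 5 elemol triethylsilyl ether; 3 acetylisocupressic acid (1.5-fold amount, excess recoverable)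
Product: 7 11-O-triethylsilyl ether of the target, via platinum alkyl cation 6 (not isolated)
Conditions: [Pt(triphos)(NCC6F5)](BF4)2 (1.1 equiv, triphos = PhP(CH2CH2PPh2)2), 2,6-di-tert-butyl-4-methylpyridine (1.2 equiv), 4 Å MS, MeNO2/CH2Cl2, −20 °C to rt; then NaBH4, THF/EtOH, 0 °C, aqueous work-up
Reagents that add atoms: none
Why: Proposed new method: the dicationic divalent platinum centre binds only the monosubstituted C1=C2 vinyl group of 5 (binding falls steeply with alkene substitution, so the isopropenyl group and both alkenes of 3 stay free), the isopropenyl terminus C3 attacks C2 anti to platinum in the Markovnikov sense, and the tertiary C4 carbenium ion is captured by the carboxyl oxygen of 3 while the hindered pyridine takes up the proton; NaBH4 then replaces the platinum–carbon bond at C1 by C–H. The closest known reaction type is the cation-olefin cyclization of 1,5-dienes started by pincer-ligated platinum dications, which is known to end by proton loss or by a tethered oxygen nucleophile and whose alkylplatinum products are known to be cleaved by NaBH4; new here is an intermolecular carboxylic acid as the terminating nucleophile. Ring A closes in a 6-endo mode through a chair transition state, the same chair that the known Cope equilibrium between elemol and hedycaryol passes through, with the C5 and C10 arms equatorial on ring B, so the trans ring fusion follows from the fixed C5 and C10 centres. The new stereocentre C4 is set by equatorial attack of the acid on the alpha face of the planar cation, the beta face being blocked by the axial C10 methyl group in a 1,3-diaxial relation, which gives the 4α-acyloxy-4β-methyl (4R) arrangement; C1 is no stereocentre after reduction. The step needs capture to outrun proton loss from the cation: the only base present is a pyridine too hindered to deprotonate or add to a tertiary carbenium ion (it serves as a proton trap in living cationic polymerisation), the C11 oxygen is silylated, and 3 is the only nucleophile in the flask. Should part of the complex instead trigger the Cope shift to the hedycaryol ether, protonation of that germacradiene at C1 leads to the same C4 cation, so both channels converge.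

Step 4
Reactants: 7 11-O-triethylsilyl ether of the target
Product: 8 target, (4R,5R,7R,10R)-11-hydroxyeudesman-4-yl (4S,5R,9S,10R)-15-acetoxylabda-8(17),13E-dien-19-oate
Conditions: HF·pyridine, pyridine, THF, 0 °C to rt
Reagents that add atoms: none
Why: Fluoride-driven Si–O cleavage (desilylation, strong Si–F bond) with pyridine-buffered HF should free the tertiary C11–OH without ionising the tertiary ester or touching the allylic acetate and the alkenes; no stereocentre is touched.

**Compound list**
1 | (+)-isocupressic acid, 15-hydroxylabda-8(17),13E-dien-19-oic acid | C=C1CC[C@@H]2[C@](C)(CCC[C@]2(C)C(=O)O)[C@H]1CC/C(C)=C/CO | starting material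
2 | mixed acetic anhydride of acetylisocupressic acid | C=C1CC[C@@H]2[C@](C)(CCC[C@]2(C)C(=O)OC(C)=O)[C@H]1CC/C(C)=C/COC(C)=O | intermediate
3 | acetylisocupressic acid, 15-acetoxylabda-8(17),13E-dien-19-oic acid | C=C1CC[C@@H]2[C@](C)(CCC[C@]2(C)C(=O)O)[C@H]1CC/C(C)=C/COC(C)=O | intermediate
4 | (−)-elemol, (1R,3S,4S) isomer | C=C[C@]1(C)CC[C@@H](C(C)(C)O)C[C@H]1C(C)=C | starting material
5 | elemol triethylsilyl ether | C=C[C@]1(C)CC[C@@H](C(C)(C)O[Si](CC)(CC)CC)C[C@H]1C(C)=C | intermediate
6 | platinum alkyl cation (tetrafluoroborate): 11-O-triethylsilyl target carrying Pt(triphos) at C1 of ring A, configuration at C1 of no consequence | C=C1CC[C@@H]2[C@](C)(CCC[C@]2(C)C(=O)O[C@]2(C)CCC([Pt-2]45[P+](c6ccccc6)(c6ccccc6)CC[P+]4(c4ccccc4)CC[P+]5(c4ccccc4)c4ccccc4)[C@]3(C)CC[C@@H](C(C)(C)O[Si](CC)(CC)CC)C[C@H]32)[C@H]1CC/C(C)=C/COC(C)=O.F[B-](F)(F)F | intermediate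
7 | 11-O-triethylsilyl ether of the target | C=C1CC[C@@H]2[C@](C)(CCC[C@]2(C)C(=O)O[C@]2(C)CCC[C@]3(C)CC[C@@H](C(C)(C)O[Si](CC)(CC)CC)C[C@H]32)[C@H]1CC/C(C)=C/COC(C)=O | intermediate
8 | CNP0141048.1, cryptomeridiol 4-O-(15-acetoxylabda-8(17),13E-dien-19-oate) | C=C1CC[C@@H]2[C@](C)(CCC[C@]2(C)C(=O)O[C@]2(C)CCC[C@]3(C)CC[C@@H](C(C)(C)O)C[C@H]32)[C@H]1CC/C(C)=C/COC(C)=O | target

**Count and risks**
Total step count: 4. Longest linear sequence: 3 steps (4 → 5 → 7 → 8); the branch 1 → 3 joins in step 3.

Steps most likely to fail:

Step 3. Proton loss from the C4 carbenium ion may outrun its capture by the hindered acid, and the vinyl group on the quaternary C10 may bind platinum too weakly. The fallback sets out from 5 and comes back at 7, with known reaction types only. Hydroboration of the vinyl group of 5 with 9-BBN (which prefers a monosubstituted over a 1,1-disubstituted alkene) and oxidation (NaOH, H2O2) should give the C2 primary alcohol F1. TsCl in pyridine should give the tosylate F2. Solvolysis in buffered aqueous 2,2,2-trifluoroethanol (2,6-lutidine, 50 °C) should close ring A by pi-participation of the isopropenyl group with loss of tosylate, and water should take the C4 cation from the alpha face to give 11-O-triethylsilylcryptomeridiol F3. Cl3CCN with catalytic KH should give the tertiary trichloroacetimidate F4. F4 should esterify 3 without promoter (cyclohexane/CH2Cl2, rt) by proton transfer, ionisation and ion-pair collapse on the alpha face, as tert-butyl trichloroacetimidate does with carboxylic acids, to give 7.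

Step 4. Ionisation of the tertiary ester C4–O bond or loss of the allylic acetate may occur while the silyl group is removed. The fallback sets out from 4 and comes back at 8: the silyl group is left out. Elemol 4 and acid 3 under the conditions of step 3 should give 8 directly through the platinum alkyl cation with free C11–OH F5 and NaBH4. The C11–OH cannot reach C4 of the trans-fused cation, so only capture by a second elemol molecule competes.

Step 1. Hydrolysis of the mixed anhydride may be incomplete or unselective, or acetyl may be lost from C15. The fallback sets out from 1 and comes back at 3: enzymatic acyl transfer replaces chemical acylation. Immobilised Candida antarctica lipase B with vinyl acetate in tert-butyl methyl ether at rt should acetylate only the primary allylic C15–OH, since the enzyme cannot activate the neopentyl carboxyl group; no new compound is made (F0).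

**Further compounds**
F1 | step 3 | C2 primary alcohol from hydroboration of 5 (vinyl turned into CH2CH2OH) | OCC[C@]1(C)CC[C@@H](C(C)(C)O[Si](CC)(CC)CC)C[C@H]1C(C)=C
F2 | step 3 | p-toluenesulfonate of F1 | Cc1ccc(cc1)S(=O)(=O)OCC[C@]1(C)CC[C@@H](C(C)(C)O[Si](CC)(CC)CC)C[C@H]1C(C)=C
F3 | step 3 | 11-O-triethylsilylcryptomeridiol | O[C@]1(C)CCC[C@]2(C)CC[C@@H](C(C)(C)O[Si](CC)(CC)CC)C[C@H]21
F4 | step 3 | C4 trichloroacetimidate of F3 | N=C(O[C@]1(C)CCC[C@]2(C)CC[C@@H](C(C)(C)O[Si](CC)(CC)CC)C[C@H]21)C(Cl)(Cl)Cl
F5 | step 4 | platinum alkyl cation (tetrafluoroborate) with free C11–OH | C=C1CC[C@@H]2[C@](C)(CCC[C@]2(C)C(=O)O[C@]2(C)CCC([Pt-2]45[P+](c6ccccc6)(c6ccccc6)CC[P+]4(c4ccccc4)CC[P+]5(c4ccccc4)c4ccccc4)[C@]3(C)CC[C@@H](C(C)(C)O)C[C@H]32)[C@H]1CC/C(C)=C/COC(C)=O.F[B-](F)(F)F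
F0 | step 1 | none | none
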